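The route rests on opening ring B, the dihydropyranone O1–C2–C3–C4–C4a–C8a (numbering of the chromene-4,7-dione target), at C2–C3 and O1–C8a. The precursor is a dearomatised 1,3-bis(silyloxy)diene made from a propanoyl group on C4a of carbocycle A. With acetaldehyde and Ti(OiPr)4/(S)-BINOL, then acid, one operation closes ring B and sets C2 and C3. The step exploits the vinylogous ester O1–C8a=C4a–C4=O and the C6 octanoic acid chain: its carboxyl is tied to O5 as a temporary δ-lactone, so only C8a can take the new oxygen, and the lactone stereocentre steers the prenyl group at C8.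

Key step: step 10

Assumptions and conventions (remarks on the chemistry):
- (1S,5S)-Verbenone is taken as enantiopure; material of lower optical purity would first be enriched or made from (−)-α-pinene of high ee.
- In step 5 the (R)-catalyst is taken to shield the face of the (E,E)-iminium ion that leads to 4S, the usual model for diarylprolinol silyl ethers. Both catalytic stages are run in one flask; should the residual amine or triol disturb the carbene stage, the crude lactol would be passed through a short silica pad first.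
- In step 8 the ligand is defined as the enantiomer matched with the substrate's own facial bias.
- In step 10 (S)-BINOL is taken to deliver the nucleophile to the Si face of acetaldehyde, the sense usual for BINOL–titanium catalysts ((R)-BINOL: Re face).
- Intermediates 8–17 carry the locants of their own names (lactone numbering); target locants are used only where stated.

Step 1
Reactants: 1 (1S,5S)-4,6,6-trimethylbicyclo[3.1.1]hept-3-en-2-one ((−)-verbenone)
Product: 2 (1S,3R)-3-acetyl-2,2-dimethylcyclobutane-1-carboxylic acid (cis-pinononic acid)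
Conditions: RuCl3·3H2O (2 mol %), NaIO4 (4.1 equiv), MeCN/EtOAc/H2O, rt
Reagents that add atoms: sodium periodate, [Na+].[O-]I(=O)(=O)=O; water, O
Why: RuO4 generated in the flask cleaves the enone C3=C4 bond with loss of C3 as CO2 (oxidative alkene cleavage), leaving acetyl and carboxyl cis on the cyclobutane with both ring stereocentres of 1 untouched.

Step 2
Reactants: 2 (1S,3R)-3-acetyl-2,2-dimethylcyclobutane-1-carboxylic acid
Product: 3 (1S,3S)-2,2-dimethyl-3-(prop-1-en-2-yl)cyclobutane-1-carboxylic acid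
Conditions: Ph3PCH3Br (2.5 equiv), KOtBu (2.5 equiv), THF, 0 °C → rt; then 1 M HCl
Reagents that add atoms: methyltriphenylphosphonium bromide, C[P+](c1ccccc1)(c1ccccc1)c1ccccc1.[Br-]
Why: Wittig methylenation of the methyl ketone proceeds on the carboxylate salt, and at this temperature the ring α-carbon should not epimerise because its enolate would carry a strained exocyclic double bond on the cyclobutane.

Step 3
Reactants: 3 (1S,3S)-2,2-dimethyl-3-(prop-1-en-2-yl)cyclobutane-1-carboxylic acid
Product: 4 [(1S,3S)-2,2-dimethyl-3-(prop-1-en-2-yl)cyclobutyl]methanol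
Conditions: LiAlH4, THF, 0 °C → rt
Reagents that add atoms: none
Why: Hydride reduction of the acid to the primary alcohol leaves the isolated alkene and both stereocentres unchanged.

Step 4
Reactants: 4 [(1S,3S)-2,2-dimethyl-3-(prop-1-en-2-yl)cyclobutyl]methanol
Product: 5 (1S,3S)-2,2-dimethyl-3-(prop-1-en-2-yl)cyclobutane-1-carbaldehyde
Conditions: Dess–Martin periodinane, CH2Cl2, 0 °C → rt
Reagents that add atoms: none
Why: Dess–Martin oxidation is neutral and stops at the aldehyde, so the α-stereocentre should be kept.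

Step 5
Reactants: 6 benzene-1,3,5-triol (phloroglucinol); 7 (2E)-oct-2-enal
Product: 9 (4S)-5,7-dihydroxy-4-pentyl-3,4-dihydro-2H-chromen-2-one, via lactol 8 (not isolated)
Conditions: (R)-2-[diphenyl(trimethylsilyloxy)methyl]pyrrolidine (20 mol %), PhCO2H (20 mol %), 6 in threefold excess, MeCN, 0 °C; then, same flask, THF, 1,3-dimesitylimidazolium chloride (10 mol %), DBU (40 mol %), 3,3',5,5'-tetra-tert-butyldiphenoquinone (1.1 equiv relative to 7), rt
Reagents that add atoms: none
Why: Iminium-catalysed Friedel–Crafts conjugate addition of the phenol carbon to the enal and hemiacetalisation give lactol 8, the (R)-catalyst shielding one face of the (E,E)-iminium ion so that C4 is set as S and the excess of the symmetric triol suppressing double alkylation; the carbene then oxidises the open hydroxy aldehyde through its acyl azolium (oxidative carbene-catalysed lactonisation), which the ortho phenol should trap intramolecularly faster than the remaining triol can, without oxidising the electron-rich ring or touching C4.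

Step 6
Reactants: 9 (4S)-5,7-dihydroxy-4-pentyl-3,4-dihydro-2H-chromen-2-one
Product: 10 (4S)-5,7-dihydroxy-4-pentyl-8-propanoyl-3,4-dihydro-2H-chromen-2-one
Conditions: EtCOCl (1.1 equiv), AlCl3 (4 equiv), PhNO2/ClCH2CH2Cl, 0 °C → rt
Reagents that add atoms: propanoyl chloride, CCC(Cl)=O
Why: Friedel–Crafts acylation is expected mainly at C8 (para to the C5 hydroxyl, ortho to the C7 hydroxyl), as with 5,7-dihydroxy-4-alkylcoumarins, any C6 isomer being removed by chromatography; no alkene is present yet, so AlCl3 is tolerated.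

Step 7
Reactants: 10 (4S)-5,7-dihydroxy-4-pentyl-8-propanoyl-3,4-dihydro-2H-chromen-2-one; 5 (1S,3S)-2,2-dimethyl-3-(prop-1-en-2-yl)cyclobutane-1-carbaldehyde
Product: 12 (4S)-6-{[(1R,3S)-2,2-dimethyl-3-(prop-1-en-2-yl)cyclobutyl]methyl}-5,7-dihydroxy-4-pentyl-8-propanoyl-3,4-dihydro-2H-chromen-2-one, via ortho-quinone methide 11 (not isolated)
Conditions: 5 in slight excess, Hantzsch ester (1.5 equiv), NaOAc (0.5 equiv), AcOH/toluene, 60 °C
Reagents that add atoms: none
Why: Three-component reductive alkylation: Knoevenagel-type condensation at C6, the only free ring carbon, gives 11, which the Hantzsch ester should reduce by conjugate hydride transfer before it can cycloadd to the isopropenyl group; amine-free conditions spare the aryl lactone, and enolisation of 5 is disfavoured by cyclobutylidene strain.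

Step 8
Reactants: 12 (4S)-6-{[(1R,3S)-2,2-dimethyl-3-(prop-1-en-2-yl)cyclobutyl]methyl}-5,7-dihydroxy-4-pentyl-8-propanoyl-3,4-dihydro-2H-chromen-2-one
Product: 13 (4S,6R)-6-{[(1R,3S)-2,2-dimethyl-3-(prop-1-en-2-yl)cyclobutyl]methyl}-7-hydroxy-6-(3-methylbut-2-en-1-yl)-4-pentyl-8-propanoyl-3,4-dihydro-2H-chromene-2,5(6H)-dione
Conditions: prenyl acetate (1.5 equiv), Pd2(dba)3·CHCl3 (2.5 mol %), N,N'-(trans-cyclohexane-1,2-diyl)bis[2-(diphenylphosphanyl)benzamide] (7.5 mol %, used as the matched enantiomer), Et3N (1.2 equiv), CH2Cl2, 0 °C → rt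
Reagents that add atoms: 3-methylbut-2-en-1-yl acetate (prenyl acetate), CC(C)=CCOC(C)=O
Why: Dearomative Tsuji–Trost alkylation: zerovalent palladium ionises the acetate and the phenoxide attacks the unsubstituted allyl terminus through C6 (O-allylation is reversible), the quaternary centre being set by attack on the face opposite the pseudoaxial C4 pentyl group, which corresponds to 6R, reinforced by the chiral ligand.

Step 9
Reactants: 13 (4S,6R)-6-{[(1R,3S)-2,2-dimethyl-3-(prop-1-en-2-yl)cyclobutyl]methyl}-7-hydroxy-6-(3-methylbut-2-en-1-yl)-4-pentyl-8-propanoyl-3,4-dihydro-2H-chromene-2,5(6H)-dione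
Product: 14 (4S,6R)-6-{[(1R,3S)-2,2-dimethyl-3-(prop-1-en-2-yl)cyclobutyl]methyl}-6-(3-methylbut-2-en-1-yl)-4-pentyl-7-[(trimethylsilyl)oxy]-8-{(1Z)-1-[(trimethylsilyl)oxy]prop-1-en-1-yl}-3,4-dihydro-2H-chromene-2,5(6H)-dione
Conditions: Me3SiOTf (2.4 equiv), Et3N (3 equiv), Et2O, −78 → 0 °C; pentane, filtration under argon, used crude
Reagents that add atoms: trimethylsilyl trifluoromethanesulfonate, C[Si](C)(C)OS(=O)(=O)C(F)(F)F
Why: Soft enolisation: the silyl triflate silylates the C7 enol and activates the basic vinylogous-ester carbonyl of the propanoyl group, whose α-proton Et3N removes to give the 1,3-bis(silyloxy)diene, while the weakly basic enol-lactone carbonyl should not be enolised.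

Step 10
Reactants: 14 (4S,6R)-6-{[(1R,3S)-2,2-dimethyl-3-(prop-1-en-2-yl)cyclobutyl]methyl}-6-(3-methylbut-2-en-1-yl)-4-pentyl-7-[(trimethylsilyl)oxy]-8-{(1Z)-1-[(trimethylsilyl)oxy]prop-1-en-1-yl}-3,4-dihydro-2H-chromene-2,5(6H)-dione; 15 acetaldehyde
Product: 17 (4S,6R,8R,9R)-6-{[(1R,3S)-2,2-dimethyl-3-(prop-1-en-2-yl)cyclobutyl]methyl}-8,9-dimethyl-6-(3-methylbut-2-en-1-yl)-4-pentyl-3,4,8,9-tetrahydro-2H,6H-pyrano[2,3-f]chromene-2,5,10-trione, via bis-silylated aldol adduct 16 (not isolated)
Conditions: 15 in threefold excess, Ti(OiPr)4 (20 mol %), (S)-1,1'-bi-2-naphthol ((S)-BINOL, 22 mol %), 4 Å molecular sieves, Et2O, −20 °C; then CF3CO2H (3 equiv), CH2Cl2, 0 °C → rt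
Reagents that add atoms: none
Why: The Ti(OiPr)4/(S)-BINOL complex activates acetaldehyde and the terminal carbon of the silyloxy diene adds to it (Mukaiyama aldol addition with silyl transfer) to give 16, after which the acid strips the silyl groups and the new hydroxyl adds to the silyloxy-bearing ring carbon (C8a of the target) with loss of silanol; overall this is a stepwise hetero-Diels–Alder reaction of a 1,3-bis(silyloxy)diene with an aldehyde, the closest known type being the chiral-Lewis-acid aldol–cyclisation route to 2,3-dihydro-4-pyranones. Ring B closes by a 6-endo-trig addition–elimination at the vinylogous-ester carbon. C2 of the target (C8 of 17) is set by the catalyst, which exposes the Si face of the aldehyde independently of the remote substrate stereocentres, and C3 (C9 of 17) is set under thermodynamic control by acid-mediated enolisation to the trans-diequatorial dimethyl arrangement. The step needs regioselectivity between the two ring carbons flanking the acyl-bearing carbon: the lactone keeps O5 acylated, so that carbon has no silyloxy donor and cannot form the stabilised oxocarbenium ion the acid-catalysed exchange requires, and closure should occur only at C8a. No free enol hydroxyl remains afterwards, so the prenyl and isopropenyl groups should survive the acid.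

Step 11
Reactants: 17 (4S,6R,8R,9R)-6-{[(1R,3S)-2,2-dimethyl-3-(prop-1-en-2-yl)cyclobutyl]methyl}-8,9-dimethyl-6-(3-methylbut-2-en-1-yl)-4-pentyl-3,4,8,9-tetrahydro-2H,6H-pyrano[2,3-f]chromene-2,5,10-trione
Product: 18 (3S)-3-[(2R,3R,8R)-8-{[(1R,3S)-2,2-dimethyl-3-(prop-1-en-2-yl)cyclobutyl]methyl}-5-hydroxy-2,3-dimethyl-8-(3-methylbut-2-en-1-yl)-4,7-dioxo-3,4,7,8-tetrahydro-2H-chromen-6-yl]octanoic acid (target)
Conditions: LiOH (2.2 equiv), THF/H2O (3:1), 0 °C, 20 min; then 1 M HCl to pH 3
Reagents that add atoms: lithium hydroxide, [Li+].[OH-]; water, O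
Why: The enol lactone is an activated ester and should be saponified within minutes at 0 °C, faster than base can open ring B by retro-oxa-Michael reaction, and acidification releases the C5 enol and the acid without touching any stereocentre.

Compound list
1 | (1S,5S)-4,6,6-trimethylbicyclo[3.1.1]hept-3-en-2-one ((−)-verbenone) | CC1=CC(=O)[C@H]2C[C@@H]1C2(C)C | starting material
2 | (1S,3R)-3-acetyl-2,2-dimethylcyclobutane-1-carboxylic acid | CC(=O)[C@@H]1C[C@H](C(=O)O)C1(C)C | intermediate
3 | (1S,3S)-2,2-dimethyl-3-(prop-1-en-2-yl)cyclobutane-1-carboxylic acid | C=C(C)[C@@H]1C[C@H](C(=O)O)C1(C)C | intermediate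
4 | [(1S,3S)-2,2-dimethyl-3-(prop-1-en-2-yl)cyclobutyl]methanol | C=C(C)[C@@H]1C[C@H](CO)C1(C)C | intermediate
5 | (1S,3S)-2,2-dimethyl-3-(prop-1-en-2-yl)cyclobutane-1-carbaldehyde | C=C(C)[C@@H]1C[C@H](C=O)C1(C)C | intermediate
6 | benzene-1,3,5-triol (phloroglucinol) | Oc1cc(O)cc(O)c1 | starting material
7 | (2E)-oct-2-enal | CCCCC/C=C/C=O | starting material
8 | (4S)-4-pentyl-3,4-dihydro-2H-chromene-2,5,7-triol (lactol, both C2 anomers) | CCCCC[C@H]1CC(O)Oc2cc(O)cc(O)c21 | intermediate
9 | (4S)-5,7-dihydroxy-4-pentyl-3,4-dihydro-2H-chromen-2-one | CCCCC[C@H]1CC(=O)Oc2cc(O)cc(O)c21 | intermediate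
10 | (4S)-5,7-dihydroxy-4-pentyl-8-propanoyl-3,4-dihydro-2H-chromen-2-one | CCCCC[C@H]1CC(=O)Oc2c(C(=O)CC)c(O)cc(O)c21 | intermediate
11 | (4S)-6-{[(1R,3S)-2,2-dimethyl-3-(prop-1-en-2-yl)cyclobutyl]methylidene}-7-hydroxy-4-pentyl-8-propanoyl-3,4-dihydro-2H-chromene-2,5(6H)-dione (ortho-quinone methide) | CCCCC[C@H]1CC(=O)OC2=C1C(=O)C(=C[C@H]3C[C@@H](C(C)=C)C3(C)C)C(O)=C2C(=O)CC | intermediate
12 | (4S)-6-{[(1R,3S)-2,2-dimethyl-3-(prop-1-en-2-yl)cyclobutyl]methyl}-5,7-dihydroxy-4-pentyl-8-propanoyl-3,4-dihydro-2H-chromen-2-one | CCCCC[C@H]1CC(=O)Oc2c(C(=O)CC)c(O)c(C[C@H]3C[C@@H](C(C)=C)C3(C)C)c(O)c21 | intermediate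
13 | (4S,6R)-6-{[(1R,3S)-2,2-dimethyl-3-(prop-1-en-2-yl)cyclobutyl]methyl}-7-hydroxy-6-(3-methylbut-2-en-1-yl)-4-pentyl-8-propanoyl-3,4-dihydro-2H-chromene-2,5(6H)-dione | CCCCC[C@H]1CC(=O)OC2=C1C(=O)[C@](CC=C(C)C)(C[C@H]3C[C@@H](C(C)=C)C3(C)C)C(O)=C2C(=O)CC | intermediate
14 | (4S,6R)-6-{[(1R,3S)-2,2-dimethyl-3-(prop-1-en-2-yl)cyclobutyl]methyl}-6-(3-methylbut-2-en-1-yl)-4-pentyl-7-[(trimethylsilyl)oxy]-8-{(1Z)-1-[(trimethylsilyl)oxy]prop-1-en-1-yl}-3,4-dihydro-2H-chromene-2,5(6H)-dione | CCCCC[C@H]1CC(=O)OC2=C1C(=O)[C@](CC=C(C)C)(C[C@H]3C[C@@H](C(C)=C)C3(C)C)C(O[Si](C)(C)C)=C2/C(O[Si](C)(C)C)=C/C | intermediate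
15 | acetaldehyde | CC=O | starting material
16 | (4S,6R)-6-{[(1R,3S)-2,2-dimethyl-3-(prop-1-en-2-yl)cyclobutyl]methyl}-6-(3-methylbut-2-en-1-yl)-8-{(3R)-2-methyl-3-[(trimethylsilyl)oxy]butanoyl}-4-pentyl-7-[(trimethylsilyl)oxy]-3,4-dihydro-2H-chromene-2,5(6H)-dione (C2 of the butanoyl group as both epimers) | CCCCC[C@H]1CC(=O)OC2=C1C(=O)[C@](CC=C(C)C)(C[C@H]3C[C@@H](C(C)=C)C3(C)C)C(O[Si](C)(C)C)=C2C(=O)C(C)[C@@H](C)O[Si](C)(C)C | intermediate
17 | (4S,6R,8R,9R)-6-{[(1R,3S)-2,2-dimethyl-3-(prop-1-en-2-yl)cyclobutyl]methyl}-8,9-dimethyl-6-(3-methylbut-2-en-1-yl)-4-pentyl-3,4,8,9-tetrahydro-2H,6H-pyrano[2,3-f]chromene-2,5,10-trione | C=C(C)[C@@H]1C[C@H](C[C@@]2(CC=C(C)C)C(=O)C4=C(OC(=O)C[C@@H]4CCCCC)C3=C2O[C@H](C)[C@@H](C)C3=O)C1(C)C | intermediate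
18 | (3S)-3-[(2R,3R,8R)-8-{[(1R,3S)-2,2-dimethyl-3-(prop-1-en-2-yl)cyclobutyl]methyl}-5-hydroxy-2,3-dimethyl-8-(3-methylbut-2-en-1-yl)-4,7-dioxo-3,4,7,8-tetrahydro-2H-chromen-6-yl]octanoic acid | C=C(C)[C@@H]1C[C@H](C[C@@]2(CC=C(C)C)C(=O)C([C@@H](CCCCC)CC(=O)O)=C(O)C3=C2O[C@H](C)[C@@H](C)C3=O)C1(C)C | target

Total step count: 11. Longest linear sequence: 9 steps (steps 1–4, then 7–11).

Steps most likely to fail

1. Step 10 (key step). What may go wrong: poor facial selectivity at the aldehyde with this hindered, fully substituted diene, attack of the new hydroxyl on the lactone-bearing ring carbon instead of C8a, or incomplete equilibration of C3 to trans. The fallback forms ring B through the O1–C2 bond instead, so that the only free enol oxygen is the nucleophile. It sets out from 14: achiral Mukaiyama aldol addition to 15 (Me3SiOTf, 10 mol %, CH2Cl2, −78 °C) would give the bis-silylated aldol F1 as a diastereomer mixture. DBU-induced elimination of silanolate and mildly acidic work-up would give the (2E)-2-methylbut-2-enoyl enol F2. A cinchona alkaloid base (quinidine or quinine, whichever delivers 2R, 10–20 mol %, toluene) would then promote the enantioface-selective 6-endo oxa-Michael addition of the C7 enol hydroxyl to the enone, the known asymmetric route to 2,3-dimethylchromanones. Brief acid treatment would adjust C3 to trans, and the route is rejoined at 17.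

2. Step 8. What may go wrong: poor facial selectivity in the dearomative prenylation, because the relay from the C4 pentyl group acts over three bonds; persistent O-allylation is a second risk. The fallback gives up catalyst control. It sets out from 12: prenyl acetate, Pd(PPh3)4 and Et3N in CH2Cl2 leave only the lactone stereocentre to direct the attack, and 13 is separated from its C6 epimer F3 by chromatography or preparative HPLC. The route is rejoined at 13.

3. Step 7. What may go wrong: sluggish condensation of the hindered α-branched aldehyde with the acyl-deactivated C6 position, α-epimerisation of 5 on prolonged heating, or cycloaddition of the quinone methide to the isopropenyl group. The fallback replaces the condensation by an sp2–sp3 cross-coupling. It sets out from 10 and 4: iodination of 10 (N-iodosuccinimide, MeCN, 0 °C) would give the 6-iodo compound F4. Alcohol 4 would be converted (PPh3, I2, imidazole; Appel reaction) into the iodide F5 and then (zinc dust, LiCl, THF) into the alkylzinc iodide F6. Negishi coupling of F4 with excess F6 (Pd(OAc)2, dicyclohexyl(2',6'-dimethoxybiphenyl-2-yl)phosphane, THF, rt, slow addition to tolerate the phenols) rejoins the route at 12.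

Further compounds
F1 | step 10 | (4S,6R)-6-{[(1R,3S)-2,2-dimethyl-3-(prop-1-en-2-yl)cyclobutyl]methyl}-6-(3-methylbut-2-en-1-yl)-8-{2-methyl-3-[(trimethylsilyl)oxy]butanoyl}-4-pentyl-7-[(trimethylsilyl)oxy]-3,4-dihydro-2H-chromene-2,5(6H)-dione (mixture at both new centres) | CCCCC[C@H]1CC(=O)OC2=C1C(=O)[C@](CC=C(C)C)(C[C@H]3C[C@@H](C(C)=C)C3(C)C)C(O[Si](C)(C)C)=C2C(=O)C(C)C(C)O[Si](C)(C)C
F2 | step 10 | (4S,6R)-6-{[(1R,3S)-2,2-dimethyl-3-(prop-1-en-2-yl)cyclobutyl]methyl}-7-hydroxy-8-[(2E)-2-methylbut-2-enoyl]-6-(3-methylbut-2-en-1-yl)-4-pentyl-3,4-dihydro-2H-chromene-2,5(6H)-dione | CCCCC[C@H]1CC(=O)OC2=C1C(=O)[C@](CC=C(C)C)(C[C@H]3C[C@@H](C(C)=C)C3(C)C)C(O)=C2C(=O)/C(C)=C/C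
F3 | step 8 | (4S,6S)-6-{[(1R,3S)-2,2-dimethyl-3-(prop-1-en-2-yl)cyclobutyl]methyl}-7-hydroxy-6-(3-methylbut-2-en-1-yl)-4-pentyl-8-propanoyl-3,4-dihydro-2H-chromene-2,5(6H)-dione | CCCCC[C@H]1CC(=O)OC2=C1C(=O)[C@@](CC=C(C)C)(C[C@H]3C[C@@H](C(C)=C)C3(C)C)C(O)=C2C(=O)CC
F4 | step 7 | (4S)-5,7-dihydroxy-6-iodo-4-pentyl-8-propanoyl-3,4-dihydro-2H-chromen-2-one | CCCCC[C@H]1CC(=O)Oc2c(C(=O)CC)c(O)c(I)c(O)c21
F5 | step 7 | (1S,3S)-1-(iodomethyl)-2,2-dimethyl-3-(prop-1-en-2-yl)cyclobutane | C=C(C)[C@@H]1C[C@H](CI)C1(C)C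
F6 | step 7 | {[(1S,3S)-2,2-dimethyl-3-(prop-1-en-2-yl)cyclobutyl]methyl}(iodo)zinc | C=C(C)[C@@H]1C[C@H](C[Zn]I)C1(C)C
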